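Readings and results come from a simulation for an exercise.

In a one-step world with the gas held steady, substrate goes by a single pseudo-first-order law, with a rate proportional to c(substrate) and to the catalyst charged. We ask what that picture tells us to charge next.

- birch: substrate 0.80 M; gas phase 51 mM (held); catalyst 8 mM; run made earlier
- flask: substrate 0.80 M; gas phase 51 mM (held); catalyst 4.0 mM; time 8.0 h

birch run (percent of the substrate charged)

| time / h | product / % | idle complex A / % |
|---|---|---|
| 0.200 | 0.3 | 0 |
| 0.667 | 1.7 | 0 |
| 1.00 | 5.7 | 0.2 |
| 1.50 | 8.5 | 0 |
| 2.50 | 13.7 | 0 |

(scatter of a reading: 1 percentage point)

- product is meant together with its idle complex A
- at the start none of the gas phase is in solution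
- no earlier run changes the charge of catalyst; that part of a forecast is a guess

- the product and idle complex A together standing at 8.0 h, as a percentage of the substrate charged
- concentration of dissolved gas in solution at 4.0 h, in percent of saturation
- the change that raises the amount of product and idle complex A together at 8.0 h, in percent of the substrate charged most ("none" if none brings more than 2 percentage points) (south-west / west / north-west / none)
- amount of product and idle complex A together at 8.0 h, in percent of the substrate charged, after south-west

- south-west: doubling the amount of catalyst, all else as stated
- west: doubling the saturation concentration of gas phase, all else as stated
- north-west: doubling the transfer coefficient of the gas phase, all else as stated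

1. The flask holds half the catalyst of the birch run. The decision is whether to restore the catalyst or to change the gas.

2. We define κ, the fall of ln c(substrate) per hour and per unit of catalyst charged. The last birch reading, 13.7% at 2.50 h, gives κ = 7.37 /M/h. That reading carries a scatter of 1 percentage point. Proportion to the catalyst is our guess, since no earlier run tests it.

3. For the flask, κ·c(catalyst)·t is 0.236. Read as a straight line, that is 23.6% of the substrate. The small correction is the substrate already used, which takes off 2.6 points. Our reckoning is 21.0%.

4. Doubling the catalyst doubles the exponent and gives 37.6%. The gain of 17 points is larger than the margin of 2 points. The birch run holds the saturation and the transfer coefficient at one value each, so κ gives us no figure for west or north-west. We choose more catalyst for the next run.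

The forecast says 27% (19% to 34%), which is above our figure. It puts the dissolved gas at 72% of saturation (50% to 92%) at 4.0 h and gives 37% (28% to 46%) after south-west. It differs from us in choosing west: “Doubling saturation doubles the rate”.

The flask gives 22.1%, with dissolved gas at 94.1% of saturation at 4.0 h. The best change is south-west, at 37.8%. It gains 16 points, against 4.9 points for west and 0.33 points for north-west.

    catalyst + product ⇌ idle complex A, settled at all times (K = 1.20 /M)
    dissolved gas + catalyst ⇌ idle complex B, settled at all times (K = 34.0 /M)
    substrate + dissolved gas + catalyst → catalyst + product (k = 450 /M²/h)
    gas phase ⇌ dissolved gas, rate k4*(csat - [dissolved gas]) (kL = 7.40 /h)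

In the flask, dissolved gas stood at 93.0% of saturation by 0.800 h, while product and idle complex A together stood at 2.31% of the substrate charged. The step from substrate to product ran on, and by 8.0 h dissolved gas stood at 0.0484 M and substrate at 77.9% of its charge, with idle complex B holding 57.6% of the catalyst charged. At 8.0 h, κ gave 21.0%, and the flask stands at 22.1%. For the same flask left until 30 h, κ gives 58.7%, and that flask stands at 58.6%.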